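**Retrosynthetic overview**

1. Numbering: lactone O1–C2(=O)–C3(side chain, carbinol C1′)=C4(Br)–C5(=C6H–I). Target 11 ⇐ silyl ether 10 ⇐ tetronic acid 9 (C4–Br from C4–OH, since C4 is a vinylogous acyl bromide) ⇐ hydroxy lactone 8 (C4 alcohol instead of ketone).
2. Key disconnection of 8: ring bonds C3–C4 (aldol addition of the enolate of ester 3 to the aldehyde carbon of ynal 4) and O1–C5 (iodolactonization of the C2 carboxylate onto the C5≡C6 alkyne), made in one flask together with C6–I.
3. Enabling feature: in the exocyclic iodo enol lactone O1–C5(=C6H–I), O1 and I are anti across C5=C6, the pattern left by anti addition of a carboxylate and I+ to a terminal alkyne. C4 lies between the enolizable C3 and C5 at carbonyl oxidation level, so the furanone ring is the sum of a C3/O1 dinucleophile (3) and a C4/C5 dielectrophile (4 + I2).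
4. The furanone is the only ring and is closed in the key step. The single lasting stereocentre C1′ (R) comes from asymmetric hydrogenation of β-keto ester 1 and is carried as a silyl ether; the C3/C4 stereocentres of 8 are transient.

Key step: step 3

**Route**

Step 1
Reactants: 1 methyl 3-oxohexanoate
Product: 2 methyl (3R)-3-hydroxyhexanoate
Conditions: H2 (50 atm), RuCl2[(R)-BINAP] (0.1 mol %), MeOH, 50 °C
Reagents that add atoms: none
Why: Noyori asymmetric hydrogenation of a β-keto ester; the (R)-BINAP–Ru catalyst, chelated by ketone and ester, should deliver hydrogen to the face that gives the (3R)-alcohol, as it does for methyl 3-oxobutanoate.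

Step 2
Reactants: 2 methyl (3R)-3-hydroxyhexanoate
Product: 3 methyl (3R)-3-[(tert-butyldimethylsilyl)oxy]hexanoate
Conditions: TBSCl, imidazole, DMF, rt
Reagents that add atoms: tert-butyldimethylsilyl chloride, CC(C)(C)[Si](C)(C)Cl
Why: Standard silylation of a secondary alcohol; the silyl ether keeps the C1′ oxygen from competing as a nucleophile in the iodocyclization and from being oxidized in step 4, and no stereocentre is touched.

Step 3
Reactants: 3 methyl (3R)-3-[(tert-butyldimethylsilyl)oxy]hexanoate; 4 3-(trimethylsilyl)prop-2-ynal
Product: 8 (5E)-3-[(1R)-1-(tert-butyldimethylsilyloxy)butyl]-4-hydroxy-5-(iodomethylidene)oxolan-2-one (C3/C4 diastereomer mixture), via lithium ester enolate 5 (not isolated), via aldol ester 6 (not isolated), via alkynyl hydroxy acid 7 (not isolated)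
Conditions: LDA, THF, −78 °C; 4, −78 °C; then LiOH, MeOH–H2O, 0 °C to rt; then AcOH to pH 8, NaHCO3, I2, MeCN, 0 °C, dark
Reagents that add atoms: iodine, II; lithium hydroxide, [Li+].[OH-]
Why: The lithium enolate of 3 adds to the aldehyde carbon of 4 (aldol addition, C3–C4; the silyl cap on the alkyne and the higher electrophilicity of the aldehyde keep the addition 1,2), hydroxide then cleaves the methyl ester and the alkynyl C–Si bond, and iodine activates the now terminal C5≡C6 bond as an iodonium ion that the C2 carboxylate opens at C5 (O1–C5) while iodine stays on C6. The closest known reactions are the aldol addition of β-silyloxy ester enolates to ynals and the iodolactonization of pent-4-ynoic acids to (E)-5-(iodomethylidene) lactones; only their telescoping is specific to this route. The lactone closes in the 5-exo-dig mode, which a terminal alkyne favours over 6-endo because the nucleophile attacks the internal, more substituted carbon of the iodonium ion. The new stereocentres at C3 and C4 form without control and need none, since both become sp2 in step 4, whereas the C5=C6 geometry is fixed by the anti opening of the iodonium ion: O1 and I end on opposite sides, that is E with iodine on the C4 side. The step needs attack by carboxylate and not by hydroxyl, and no iodination of the acetylenic C–H: the C1′ oxygen is silylated, the C4 hydroxyl could only close a three- or four-membered ring, and at pH 8 the diisopropylamine is protonated and the medium is too weakly basic for alkynyl iodide formation.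

Step 4
Reactants: 8 (5E)-3-[(1R)-1-(tert-butyldimethylsilyloxy)butyl]-4-hydroxy-5-(iodomethylidene)oxolan-2-one
Product: 9 (5E)-3-[(1R)-1-(tert-butyldimethylsilyloxy)butyl]-4-hydroxy-5-(iodomethylidene)furan-2(5H)-one
Conditions: Dess–Martin periodinane, NaHCO3, CH2Cl2, 0 °C to rt
Reagents that add atoms: none
Why: Dess–Martin oxidation of the secondary C4 alcohol gives the 2,4-dione, which should enolize to the 3-substituted tetronic acid and thereby erase the C3 and C4 stereocentres, under buffered conditions that should leave the silyl ether and the (E)-iodoalkene untouched.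

Step 5
Reactants: 9 (5E)-3-[(1R)-1-(tert-butyldimethylsilyloxy)butyl]-4-hydroxy-5-(iodomethylidene)furan-2(5H)-one
Product: 10 (5E)-4-bromo-3-[(1R)-1-(tert-butyldimethylsilyloxy)butyl]-5-(iodomethylidene)furan-2(5H)-one
Conditions: (COBr)2, DMF, CH2Cl2, 0 °C
Reagents that add atoms: oxalyl bromide, O=C(Br)C(=O)Br
Why: Vilsmeier-type deoxybromination of a vinylogous acid: the tetronic acid oxygen is activated as its iminium ether and bromide replaces it by addition–elimination at C4, the standard conversion of tetronic acids into 4-bromofuranones.

Step 6
Reactants: 10 (5E)-4-bromo-3-[(1R)-1-(tert-butyldimethylsilyloxy)butyl]-5-(iodomethylidene)furan-2(5H)-one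
Product: 11 (5E)-4-bromo-3-[(1R)-1-hydroxybutyl]-5-(iodomethylidene)furan-2(5H)-one
Conditions: 48% aq HF, MeCN, 0 °C
Reagents that add atoms: none
Why: Acidic fluoride cleavage of a secondary silyl ether, chosen because it contains no base or strong nucleophile that could add to C4 or C6; C1′ is not a reaction centre, so the (R) configuration and the (E) geometry should be retained.

**Compound list**

1 | methyl 3-oxohexanoate | CCCC(=O)CC(=O)OC | starting material
2 | methyl (3R)-3-hydroxyhexanoate | CCC[C@@H](O)CC(=O)OC | intermediate
3 | methyl (3R)-3-[(tert-butyldimethylsilyl)oxy]hexanoate | CCC[C@@H](O[Si](C)(C)C(C)(C)C)CC(=O)OC | intermediate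
4 | 3-(trimethylsilyl)prop-2-ynal | C[Si](C)(C)C#CC=O | starting material
5 | lithium enolate of ester 3, lithium (3R)-3-(tert-butyldimethylsilyloxy)-1-methoxyhex-1-en-1-olate | CCC[C@@H](O[Si](C)(C)C(C)(C)C)C=C([O-])OC.[Li+] | intermediate
6 | methyl 2-[(1R)-1-(tert-butyldimethylsilyloxy)butyl]-3-hydroxy-5-(trimethylsilyl)pent-4-ynoate, diastereomer mixture at C2 and C3 | CCC[C@@H](O[Si](C)(C)C(C)(C)C)C(C(O)C#C[Si](C)(C)C)C(=O)OC | intermediate
7 | 2-[(1R)-1-(tert-butyldimethylsilyloxy)butyl]-3-hydroxypent-4-ynoic acid, diastereomer mixture at C2 and C3 | CCC[C@@H](O[Si](C)(C)C(C)(C)C)C(C(O)C#C)C(=O)O | intermediate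
8 | (5E)-3-[(1R)-1-(tert-butyldimethylsilyloxy)butyl]-4-hydroxy-5-(iodomethylidene)oxolan-2-one, diastereomer mixture at C3 and C4 | CCC[C@@H](O[Si](C)(C)C(C)(C)C)C1C(O)/C(=C\I)OC1=O | intermediate
9 | (5E)-3-[(1R)-1-(tert-butyldimethylsilyloxy)butyl]-4-hydroxy-5-(iodomethylidene)furan-2(5H)-one | CCC[C@@H](O[Si](C)(C)C(C)(C)C)C1=C(O)/C(=C\I)OC1=O | intermediate
10 | (5E)-4-bromo-3-[(1R)-1-(tert-butyldimethylsilyloxy)butyl]-5-(iodomethylidene)furan-2(5H)-one | CCC[C@@H](O[Si](C)(C)C(C)(C)C)C1=C(Br)/C(=C\I)OC1=O | intermediate
11 | (5E)-4-bromo-3-[(1R)-1-hydroxybutyl]-5-(iodomethylidene)furan-2(5H)-one | CCC[C@@H](O)C1=C(Br)/C(=C\I)OC1=O | target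

**Step count and risks**

Total step count: 6. Longest linear sequence: 6 steps (1 → 11).

Steps most likely to fail:

Step 3. The telescoped sequence may suffer from loss of silanolate from the enolate (E1cB), from retro-aldol cleavage or incomplete hydrolysis of the hindered ester in the unpurified mixture, or from iodination of the acetylenic C–H if the base is not fully neutralised. The fallback sets out from 3 and avoids a basic aldolate. Silylation of enolate 5 (LDA, TMSCl, THF, −78 °C) should give the ketene silyl acetal F1. A Mukaiyama aldol addition of F1 to 4 (BF3·OEt2, CH2Cl2, −78 °C) should give aldol ester 6, which is now isolated. Hydrolysis (LiOH, THF–MeOH–H2O) should give hydroxy acid 7, purified as such. Iodolactonization with N-iodosuccinimide and KHCO3 in CH2Cl2 should then give 8, where the fallback comes back to the route.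

Step 5. The HBr and free bromide of the Vilsmeier conditions may cause E-to-Z isomerization of the iodoalkene (which relieves the I/Br contact), halide exchange at C6 by addition–elimination, or loss of the silyl ether. The fallback sets out from 9. Triflic anhydride and 2,6-lutidine (CH2Cl2, −78 °C) should give the enol triflate F2. Lithium bromide (THF, 0 °C) should then replace the triflate by addition–elimination at C4 without acid and give 10, where the fallback comes back to the route.

Step 1. Facial selectivity in the hydrogenation may be incomplete, and because no later step creates a lasting second stereocentre, a shortfall in enantiomeric purity cannot be corrected downstream. The fallback sets out from 1 and comes back at 2: reduction with an (R)-selective, NADPH-dependent ketoreductase with glucose/glucose dehydrogenase cofactor recycling (phosphate buffer pH 7, 30 °C). It makes no new compound.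

Further compounds
F1 | step 3 | {[(3R)-3-(tert-butyldimethylsilyloxy)-1-methoxyhex-1-en-1-yl]oxy}trimethylsilane (ketene silyl acetal of 3) | CCC[C@@H](O[Si](C)(C)C(C)(C)C)C=C(OC)O[Si](C)(C)C
F2 | step 5 | (5E)-3-[(1R)-1-(tert-butyldimethylsilyloxy)butyl]-5-(iodomethylidene)-2-oxo-2,5-dihydrofuran-4-yl trifluoromethanesulfonate | CCC[C@@H](O[Si](C)(C)C(C)(C)C)C1=C(OS(=O)(=O)C(F)(F)F)/C(=C\I)OC1=O
F0 | step 1 | none | none
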